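**Retrosynthetic overview**
- The spiro centre is formed last: the target is disconnected to a ring A hydroxy enol ether (5-substituted 2,3-dihydrofuran carrying a free (S)-3-hydroxybutyl arm), closed by catalyst-controlled kinetic spiroketalisation with a confined chiral Brønsted acid instead of thermodynamic ketalisation of a dihydroxy ketone.
- The dihydrofuran comes from a homopropargylic alcohol (5-endo-dig cycloisomerisation), itself made by Yamaguchi–Hirao alkynylation of a phthalide-tethered (S)-epoxide with silyl-protected (S)-hex-5-yn-2-ol, the lactone being already in place.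
- The epoxide comes from (S)-3-butenylphthalide and (S)-1,2-epoxy-5-hexene (cross-metathesis, hydrogenation); the alkyne from (S)-propylene oxide and 1-(trimethylsilyl)propyne.
- The phthalide comes from 2-bromo-3,5-dimethoxybenzaldehyde: catalytic asymmetric butenyl addition sets C3, carbonylative lactonisation closes the lactone.
- Ring order: phthalide lactone, then ring A (dihydrofuran), then ring B with the spiro centre.

Assumption: the (S) ligand in step 1 and the (S,S) acid in step 11 are taken as the antipodes that give the 3S and 5''S centres (neither sense is proven for these substrates; if one is reversed its antipode is used, nothing else changes); 1, 2, 6, 9 and 10 are bought.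

**Step 1**
Reactants: 1 2-bromo-3,5-dimethoxybenzaldehyde; 2 but-3-enylmagnesium bromide
Product: 4 (S)-1-(2-bromo-3,5-dimethoxyphenyl)pent-4-en-1-ol, via but-3-enyltitanium triisopropoxide 3 (not isolated)
Conditions: 2, Ti(OiPr)4, CH2Cl2, −78 °C; then slow addition to 1, (S)-3-(3,5-diphenylphenyl)-H8-BINOL (3 mol%), Ti(OiPr)4, CH2Cl2, 0 °C; aq. HCl
Reagents that add atoms: none
Why: Titanium–BINOLate-catalysed enantioselective 1,2-alkylation of an aryl aldehyde, in which the non-basic alkyltitanium 3 delivers the butenyl group to the Si face inside the chiral titanium complex, setting the future phthalide C3 as S (ee of 90% or more expected, to be checked as the Mosher ester) and leaving the aryl bromide untouched.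

**Step 2**
Reactants: 4 (S)-1-(2-bromo-3,5-dimethoxyphenyl)pent-4-en-1-ol
Product: 5 (S)-3-(but-3-enyl)-5,7-dimethoxyisobenzofuran-1(3H)-one
Conditions: Pd(OAc)2 (5 mol%), Xantphos (6 mol%), CO (1 atm), Et3N, toluene, 90 °C
Reagents that add atoms: carbon monoxide, [C-]#[O+]
Why: Palladium-catalysed carbonylative lactonisation (intramolecular alkoxycarbonylation): zerovalent palladium inserts into the Ar–Br bond, CO inserts, and the neighbouring benzylic hydroxyl captures the acylpalladium to close the five-membered lactone without touching the C–O stereocentre, the chelating Xantphos suppressing Heck cyclisation onto the remote alkene.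

**Step 3**
Reactants: 5 (S)-3-(but-3-enyl)-5,7-dimethoxyisobenzofuran-1(3H)-one; 6 (S)-2-(but-3-enyl)oxirane (4 equiv)
Product: 7 (S)-5,7-dimethoxy-3-{6-[(S)-oxiran-2-yl]hex-3-enyl}isobenzofuran-1(3H)-one (E/Z mixture)
Conditions: second-generation Hoveyda–Grubbs catalyst (5 mol%), CH2Cl2, 40 °C
Reagents that add atoms: none
Why: Olefin cross-metathesis of two unhindered terminal alkenes, driven to the cross product by the excess of the cheap epoxide and loss of ethene; the E/Z ratio is irrelevant because the alkene is reduced next, and epoxide and lactone are inert to the ruthenium carbene.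

**Step 4**
Reactants: 7 (S)-5,7-dimethoxy-3-{6-[(S)-oxiran-2-yl]hex-3-enyl}isobenzofuran-1(3H)-one
Product: 8 (S)-5,7-dimethoxy-3-{6-[(S)-oxiran-2-yl]hexyl}isobenzofuran-1(3H)-one
Conditions: H2 (3 atm), RhCl(PPh3)3 (10 mol%), benzene/EtOH 1:1, rt
Reagents that add atoms: none
Why: Homogeneous hydrogenation saturates the 1,2-disubstituted alkene and, unlike palladium on carbon, cannot hydrogenolyse the terminal epoxide or the benzylic lactone C–O bond.

**Step 5**
Reactants: 9 (S)-2-methyloxirane; 10 trimethyl(prop-1-ynyl)silane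
Product: 12 (S)-6-(trimethylsilyl)hex-5-yn-2-ol, via 3-(trimethylsilyl)prop-2-ynyllithium 11 (not isolated)
Conditions: 10, n-BuLi, THF, −78 °C; then 9, BF3·OEt2, −78 °C; aq. NH4Cl
Reagents that add atoms: none
Why: SN2 opening of the terminal epoxide at its CH2 carbon by the propargylic lithium reagent under BF3 activation (the silyl group blocks the allenyl terminus) leaves the stereocentre untouched, so the S centre of 9 becomes C7'' of the target.

**Step 6**
Reactants: 12 (S)-6-(trimethylsilyl)hex-5-yn-2-ol
Product: 13 (S)-tert-butyldimethyl{[6-(trimethylsilyl)hex-5-yn-2-yl]oxy}silane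
Conditions: TBSCl, imidazole, DMF, rt
Reagents that add atoms: tert-butyldimethylsilyl chloride (TBSCl), CC(C)(C)[Si](C)(C)Cl
Why: Standard silylation of a secondary alcohol gives an ether that survives acetylide formation, BF3 at −78 °C and divalent palladium, and that fluoride later removes without acid.

**Step 7**
Reactants: 13 (S)-tert-butyldimethyl{[6-(trimethylsilyl)hex-5-yn-2-yl]oxy}silane
Product: 14 (S)-tert-butyl(hex-5-yn-2-yloxy)dimethylsilane
Conditions: K2CO3, MeOH, rt
Reagents that add atoms: none
Why: Base-catalysed methanolysis of the alkynyl C–Si bond (protodesilylation) frees the terminal alkyne while the silyl ether is untouched.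

**Step 8**
Reactants: 14 (S)-tert-butyl(hex-5-yn-2-yloxy)dimethylsilane (2 equiv); 8 (S)-5,7-dimethoxy-3-{6-[(S)-oxiran-2-yl]hexyl}isobenzofuran-1(3H)-one
Product: 16 (S)-3-[(7S,13S)-13-(tert-butyldimethylsilyloxy)-7-hydroxytetradec-9-ynyl]-5,7-dimethoxyisobenzofuran-1(3H)-one, via [(S)-5-(tert-butyldimethylsilyloxy)hex-1-ynyl]lithium 15 (not isolated)
Conditions: 14, n-BuLi, THF, −78 °C; BF3·OEt2; then 8, −78 °C, 1 h; aq. NH4Cl at −78 °C
Reagents that add atoms: none
Why: Yamaguchi–Hirao alkynylation, in which the BF3-activated acetylide opens the terminal epoxide at CH2 within minutes at −78 °C, faster than it adds to the hindered, electron-rich aryl lactone, and carries the S epoxide carbon over unchanged as the homopropargylic carbinol (future C2'').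

**Step 9**
Reactants: 16 (S)-3-[(7S,13S)-13-(tert-butyldimethylsilyloxy)-7-hydroxytetradec-9-ynyl]-5,7-dimethoxyisobenzofuran-1(3H)-one
Product: 17 (S)-3-{6-[(S)-5-((S)-3-(tert-butyldimethylsilyloxy)butyl)-2,3-dihydrofuran-2-yl]hexyl}-5,7-dimethoxyisobenzofuran-1(3H)-one
Conditions: PdCl2(PhCN)2 (5 mol%), 4 Å MS, dry Et2O, rt; filtration through basic alumina
Reagents that add atoms: none
Why: 5-endo-dig cycloisomerisation of a homopropargylic alcohol (anti-oxypalladation by divalent palladium, then protodepalladation) gives ring A as its enol ether; 4-exo attack is not viable, so the regiochemistry is fixed, and the silyl ether stops the second hydroxyl from closing to a spiroketal unselectively.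

**Step 10**
Reactants: 17 (S)-3-{6-[(S)-5-((S)-3-(tert-butyldimethylsilyloxy)butyl)-2,3-dihydrofuran-2-yl]hexyl}-5,7-dimethoxyisobenzofuran-1(3H)-one
Product: 18 (S)-3-{6-[(S)-5-((S)-3-hydroxybutyl)-2,3-dihydrofuran-2-yl]hexyl}-5,7-dimethoxyisobenzofuran-1(3H)-one
Conditions: Bu4NF, THF, 0 °C to rt; aq. NaHCO3; Et3N-deactivated silica
Reagents that add atoms: none
Why: Fluoride cleavage of the silyl ether under basic, acid-free conditions lets the acid-labile hydroxy enol ether be isolated without premature, unselective spiroketalisation.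

**Step 11**
Reactants: 18 (S)-3-{6-[(S)-5-((S)-3-hydroxybutyl)-2,3-dihydrofuran-2-yl]hexyl}-5,7-dimethoxyisobenzofuran-1(3H)-one
Product: 19 (S)-5,7-dimethoxy-3-{6-[(2S,5S,7S)-7-methyl-1,6-dioxaspiro[4.4]nonan-2-yl]hexyl}isobenzofuran-1(3H)-one
Conditions: (S,S)-imidodiphosphoric acid built from two 3,3'-bis(2,4,6-triethylphenyl)-BINOL units (5 mol%), 4 Å MS, MTBE, −35 °C; Et3N quench
Reagents that add atoms: none
Why: Proposed new method: the confined chiral acid protonates the enol ether at C4 of ring A and its conjugate base steers the pendant hydroxyl onto C5 of the resulting oxocarbenium ion within the ion pair (kinetic, near-concerted syn addition); the closest known reaction is the chiral phosphoric or imidodiphosphoric acid-catalysed asymmetric spiroacetalisation of simple hydroxy enol ethers, and here the catalyst must direct attack to the face cis to the C2'' chain against a small intrinsic bias to give 5''S, with low temperature and sieves preventing acid equilibration and chromatography removing the minor 5''R epimer.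

**Compound list**
1 | 2-bromo-3,5-dimethoxybenzaldehyde | COc1cc(OC)c(Br)c(C=O)c1 | starting material
2 | but-3-enylmagnesium bromide | C=CCC[Mg]Br | starting material
3 | but-3-enyltitanium triisopropoxide | C=CCC[Ti](OC(C)C)(OC(C)C)OC(C)C | intermediate
4 | (S)-1-(2-bromo-3,5-dimethoxyphenyl)pent-4-en-1-ol | COc1cc(OC)c(Br)c(c1)[C@H](CCC=C)O | intermediate
5 | (S)-3-(but-3-enyl)-5,7-dimethoxyisobenzofuran-1(3H)-one | COc1cc(OC)c2c(c1)[C@H](CCC=C)OC2=O | intermediate
6 | (S)-2-(but-3-enyl)oxirane | C=CCC[C@H]1CO1 | starting material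
7 | (S)-5,7-dimethoxy-3-{6-[(S)-oxiran-2-yl]hex-3-enyl}isobenzofuran-1(3H)-one (E/Z mixture) | COc1cc(OC)c2c(c1)[C@H](CCC=CCC[C@H]1CO1)OC2=O | intermediate
8 | (S)-5,7-dimethoxy-3-{6-[(S)-oxiran-2-yl]hexyl}isobenzofuran-1(3H)-one | COc1cc(OC)c2c(c1)[C@H](CCCCCC[C@H]1CO1)OC2=O | intermediate
9 | (S)-2-methyloxirane | C[C@H]1CO1 | starting material
10 | trimethyl(prop-1-ynyl)silane | CC#C[Si](C)(C)C | starting material
11 | 3-(trimethylsilyl)prop-2-ynyllithium | [Li]CC#C[Si](C)(C)C | intermediate
12 | (S)-6-(trimethylsilyl)hex-5-yn-2-ol | C[C@H](O)CCC#C[Si](C)(C)C | intermediate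
13 | (S)-tert-butyldimethyl{[6-(trimethylsilyl)hex-5-yn-2-yl]oxy}silane | C[C@H](O[Si](C)(C)C(C)(C)C)CCC#C[Si](C)(C)C | intermediate
14 | (S)-tert-butyl(hex-5-yn-2-yloxy)dimethylsilane | C[C@H](O[Si](C)(C)C(C)(C)C)CCC#C | intermediate
15 | [(S)-5-(tert-butyldimethylsilyloxy)hex-1-ynyl]lithium | C[C@H](O[Si](C)(C)C(C)(C)C)CCC#C[Li] | intermediate
16 | (S)-3-[(7S,13S)-13-(tert-butyldimethylsilyloxy)-7-hydroxytetradec-9-ynyl]-5,7-dimethoxyisobenzofuran-1(3H)-one | COc1cc(OC)c2c(c1)[C@H](CCCCCC[C@H](O)CC#CCC[C@H](C)O[Si](C)(C)C(C)(C)C)OC2=O | intermediate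
17 | (S)-3-{6-[(S)-5-((S)-3-(tert-butyldimethylsilyloxy)butyl)-2,3-dihydrofuran-2-yl]hexyl}-5,7-dimethoxyisobenzofuran-1(3H)-one | COc1cc(OC)c2c(c1)[C@H](CCCCCC[C@H]1CC=C(CC[C@H](C)O[Si](C)(C)C(C)(C)C)O1)OC2=O | intermediate
18 | (S)-3-{6-[(S)-5-((S)-3-hydroxybutyl)-2,3-dihydrofuran-2-yl]hexyl}-5,7-dimethoxyisobenzofuran-1(3H)-one | COc1cc(OC)c2c(c1)[C@H](CCCCCC[C@H]1CC=C(CC[C@H](C)O)O1)OC2=O | intermediate
19 | (S)-5,7-dimethoxy-3-{6-[(2S,5S,7S)-7-methyl-1,6-dioxaspiro[4.4]nonan-2-yl]hexyl}isobenzofuran-1(3H)-one | COc1cc(OC)c2c(c1)[C@H](CCCCCC[C@H]1CC[C@]3(CC[C@H](C)O3)O1)OC2=O | target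

**Totals**
Total step count: 11. Longest linear sequence: 8 steps (steps 1, 2, 3, 4, 8, 9, 10, 11, from 1).

**Steps most likely to fail**

Step 11 (catalyst-controlled spiro centre; the sense and level of selectivity are untested on this substrate). The fallback sets out from 18 and gives up kinetic control. Camphorsulfonic acid (10 mol%) in CH2Cl2 at rt closes the spiroketal under thermodynamic control and gives 19 together with its spiro epimer (S)-5,7-dimethoxy-3-{6-[(2S,5R,7S)-7-methyl-1,6-dioxaspiro[4.4]nonan-2-yl]hexyl}isobenzofuran-1(3H)-one F1, in roughly equal amounts. The two are separated by preparative HPLC, and F1 is re-equilibrated with the same acid and recycled, so the fallback comes back to the route at 19.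

Step 9 (the enol ether may hydrate, isomerise or decompose on the metal). The fallback sets out from 16 and replaces the catalytic cycloisomerisation by an electrophile-induced ring closure. Iodine and NaHCO3 in MeCN at 0 °C effect 5-endo-dig iodoetherification to the less electron-rich, chromatography-stable (S)-3-{6-[(S)-5-((S)-3-(tert-butyldimethylsilyloxy)butyl)-4-iodo-2,3-dihydrofuran-2-yl]hexyl}-5,7-dimethoxyisobenzofuran-1(3H)-one F2. Its C–I bond is then reduced with Bu3SnH and catalytic Pd(PPh3)4 (zerovalent palladium) in THF at rt, which comes back to the route at 17.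

Step 8 (the acetylide may add to the lactone carbonyl). The fallback sets out from 4 and keeps the lactone masked as the aryl bromide until the alkyne is in place. Cross-metathesis of 4 with 6 (second-generation Hoveyda–Grubbs catalyst) gives (S)-1-(2-bromo-3,5-dimethoxyphenyl)-7-[(S)-oxiran-2-yl]hept-4-en-1-ol F3. Hydrogenation over RhCl(PPh3)3, which spares the aryl bromide, gives (S)-1-(2-bromo-3,5-dimethoxyphenyl)-7-[(S)-oxiran-2-yl]heptan-1-ol F4. Alkynylation with 15 (3 equiv, BF3·OEt2, −78 °C, the benzylic hydroxyl carried as its lithium alkoxide) gives (1S,8S,14S)-1-(2-bromo-3,5-dimethoxyphenyl)-14-(tert-butyldimethylsilyloxy)pentadec-10-yne-1,8-diol F5. Carbonylative lactonisation as in step 2 (Pd(OAc)2, Xantphos, CO, Et3N) then closes the phthalide and comes back to the route at 16.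

**Further compounds**
F1 | step 11 | (S)-5,7-dimethoxy-3-{6-[(2S,5R,7S)-7-methyl-1,6-dioxaspiro[4.4]nonan-2-yl]hexyl}isobenzofuran-1(3H)-one | COc1cc(OC)c2c(c1)[C@H](CCCCCC[C@H]1CC[C@@]3(CC[C@H](C)O3)O1)OC2=O
F2 | step 9 | (S)-3-{6-[(S)-5-((S)-3-(tert-butyldimethylsilyloxy)butyl)-4-iodo-2,3-dihydrofuran-2-yl]hexyl}-5,7-dimethoxyisobenzofuran-1(3H)-one | COc1cc(OC)c2c(c1)[C@H](CCCCCC[C@H]1CC(I)=C(CC[C@H](C)O[Si](C)(C)C(C)(C)C)O1)OC2=O
F3 | step 8 | (S)-1-(2-bromo-3,5-dimethoxyphenyl)-7-[(S)-oxiran-2-yl]hept-4-en-1-ol | COc1cc(OC)c(Br)c(c1)[C@@H](O)CCC=CCC[C@H]1CO1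
F4 | step 8 | (S)-1-(2-bromo-3,5-dimethoxyphenyl)-7-[(S)-oxiran-2-yl]heptan-1-ol | COc1cc(OC)c(Br)c(c1)[C@@H](O)CCCCCC[C@H]1CO1
F5 | step 8 | (1S,8S,14S)-1-(2-bromo-3,5-dimethoxyphenyl)-14-(tert-butyldimethylsilyloxy)pentadec-10-yne-1,8-diol | COc1cc(OC)c(Br)c(c1)[C@@H](O)CCCCCC[C@H](O)CC#CCC[C@H](C)O[Si](C)(C)C(C)(C)C
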